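In the alpha run at −25 °C the fraction of substrate left fell nearly in a straight line, a near zero-order stretch, and in the zeta run at 18 °C it fell the same way, so I reckoned with the fraction left and not with the target made.

alpha run (percent of the substrate charged)

| time / min | target / % | substrate / % |
|---|---|---|
| 1.00 | 11 | 87 |
| 2.00 | 20 | 82 |
| 3.00 | 29 | 71 |
| 4.00 | 42 | 61 |
| 8.00 | 74 | 24 |
| 12.0 | 95 | 5 |

zeta run (percent of the substrate charged)

| time / s | target / % | substrate / % |
|---|---|---|
| 10.0 | 22 | 81 |
| 12.0 | 27 | 72 |
| 20.0 | 43 | 52 |
| 30.0 | 61 | 36 |
| 60.0 | 92 | 4 |
| 90.0 | 93 | 4 |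

(readings scatter by 2 percentage points)

| flask | substrate | free enzyme | temperature | remark | time |
|---|---|---|---|---|---|
| alpha | 0.10 M | 0.67 µM | −25 °C | run made earlier |  |
| zeta | 0.10 M | 1.5 µM | 18 °C | run made earlier |  |
| green | 0.10 M | 1.0 µM | 5 °C |  | 2.5 min |
| amber | 0.10 M | 1.0 µM | 30 °C |  | 2.5 min |
| violet | 0.10 M | 1.0 µM | 55 °C |  | 2.5 min |
| teal | 0.10 M | 1.0 µM | −20 °C |  | 2.5 min |

* the flask with the highest amount of target, in percent of the substrate charged ("all alike" if they lie within 1.5 percentage points) (green / amber / violet / teal / all alike)
* final target, as a percentage of the substrate charged, in green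
* final target, as a percentage of the substrate charged, in amber
* final target, as a percentage of the substrate charged, in violet
* final target, as a percentage of the substrate charged, in teal

- the earlier runs were read with a standard deviation of 2 percentage points

My decision was whether to keep 1.0 µM of free enzyme and 2.5 min in the planned flasks. I took the clearing time τ as the time that 1.0 µM of free enzyme needs to bring the fraction left to zero at the straight-line pace. The alpha run left 24% after 8.00 min with 0.67 µM, so scaled to 1.0 µM its reading gave τ = 7.05 min. The zeta run left 36% after 30.0 s with 1.5 µM, which gave τ = 1.17 min. Both carry the scatter of 2 points.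

The two readings gave an apparent activation energy of 25.1 kJ/mol. With it, teal had τ = 5.55 min, longer than the 2.5 min of the run, so I expected teal unfinished with 55.0% of its substrate left. Green had τ = 1.90 min, shorter than the run. For violet at 55 °C, beyond both runs, I reckoned 21.9 s, the clearing time of violet, which held if the free enzyme lasted that long. I left the charge and the time as they stood.

The forecast chose amber, with 92% in green, 93.5% in amber, 92% in violet and 46% in teal, and said of violet: “The enzyme may die”.

The flasks gave 93.9% in green, the highest, against 87.6% in amber, 46.2% in teal and 0% in violet.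

    free enzyme → unfolded enzyme (k = 9.10 × 10⁻⁴ /s, Ea = 255 kJ/mol)
    substrate + free enzyme → target + free enzyme, rate k2*[substrate]*[free enzyme]/(1 + ([substrate]/Km2) + ([substrate]/Ksi2)^2) (37.0 mM, 0.0890 M, k = 1.10 × 10⁵ /M/s, Ea = 25.0 kJ/mol)
    substrate + target → side product (k = 0.0750 /M/s, Ea = 63.0 kJ/mol)
    (constants at 30 °C)

In violet the half-life of target against the conversion of substrate + target into side product was 0.24 min at the asked time, shorter than the 2.5 min of the run. Target there stood at 0.0637% after 1.25 min, when free enzyme was already 0%, and 0% at the end, with 95% of the substrate left although my τ for violet was 21.9 s. For the neighbour of violet with 4.0 × 10⁻⁶ M of free enzyme the same reckoning gives τ = 5.47 s, and that neighbour ended with 81% of its substrate left, against 95% in violet, and target at 0.0183%.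

The data were generated by integration for substances that don't exist; the scatter is artificial.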